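**Retrosynthetic overview**
- The last events are unmasking of the C11 hydroxyl, esterification at C4 with 3-methylbut-2-enoic anhydride, and hydroxyl-directed peracid epoxidation of the ring (5Z)-alkene; the oxirane is the last ring formed.
- The ten-membered carbocycle and the trans-fused α-methylene-γ-lactone arise in one operation: a chromium-catalysed intramolecular 2-(methoxycarbonyl)allylation of an α-silyloxy aldehyde by a 2-(bromomethyl)enoate (C3a–C11a bond; carbocycle first, lactone in the same pot).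
- The open-chain bromo aldehyde comes from a palladium-catalysed B-alkyl Suzuki–Miyaura union (C6–C7 bond) of a western C7 alkene and an eastern C8 (Z)-vinyl iodide.
- West: prop-2-yn-1-ol and allyl bromide, with Sharpless epoxidation and AlMe3 opening setting C10 and C11. East: (2S)-but-3-ene-1,2-diol (C4) and methyl prop-2-ynoate, via ozonolysis, Z-selective iodo-olefination and vinylalane addition.

Abbreviations and locants: TES = triethylsilyl, TBS = tert-butyldimethylsilyl, TMS = trimethylsilyl. Target locants follow cyclodeca[b]furan numbering (O1, C2 carbonyl, C3 methylidene carbon, C3a ring fusion, C4 ester carbon, C5–C6 oxirane, C10 methyl-bearing carbon, C11 carbinol, C11a lactone carbinol).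

Assumption: the code CNP0119422.2 denotes exactly the given SMILES; silylating agents, the phosphonium salt, AlMe3 and the oxidants are treated as reagents.

**Western fragment**

Step 1
Reactants: 1 prop-2-yn-1-ol; 2 3-bromoprop-1-ene (allyl bromide)
Product: 3 hex-5-en-2-yn-1-ol
Conditions: CuI (5 mol %), K2CO3, n-Bu4NI (10 mol %), DMF, rt
Reagents that add atoms: none
Why: Copper-catalysed alkyne allylation (the copper acetylide formed under carbonate base substitutes the allylic bromide) gives the skipped enyne, which has no stereocentre.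

Step 2
Reactants: 3 hex-5-en-2-yn-1-ol
Product: 4 (2E)-hexa-2,5-dien-1-ol
Conditions: LiAlH4, THF, 0 °C → reflux; aqueous NaOH work-up
Reagents that add atoms: none
Why: trans-Hydroalumination of the propargylic alcohol through its alkoxyaluminate gives only the E allylic alcohol and leaves the isolated terminal alkene untouched.

Step 3
Reactants: 4 (2E)-hexa-2,5-dien-1-ol
Product: 5 [(2S,3S)-3-(prop-2-en-1-yl)oxiran-2-yl]methanol
Conditions: Ti(OiPr)4 (5 mol %), L-(+)-diethyl tartrate (6 mol %), t-BuOOH, 4 Å molecular sieves, CH2Cl2, −20 °C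
Reagents that add atoms: tert-butyl hydroperoxide, CC(C)(C)OO
Why: Sharpless asymmetric epoxidation with L-(+)-tartrate delivers the titanium-bound peroxide oxygen to the face of the E allylic alcohol that gives the (2S,3S) epoxide, fixing the later C11 centre and the centre inverted in step 4.

Step 4
Reactants: 5 [(2S,3S)-3-(prop-2-en-1-yl)oxiran-2-yl]methanol
Product: 6 (2R,3R)-3-methylhex-5-ene-1,2-diol
Conditions: AlMe3 (3 equiv), hexane/CH2Cl2, 0 °C → rt
Reagents that add atoms: trimethylaluminium, C[Al](C)C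
Why: Regioselective opening of the 2,3-epoxy alcohol, in which the aluminium alkoxide directs methyl to C3 with inversion, turns the trans epoxide into the anti 3-methyl-1,2-diol and sets the later C10 centre.

Step 5
Reactants: 6 (2R,3R)-3-methylhex-5-ene-1,2-diol
Product: 8 (2R,3R)-2-(TBSO)-3-methyl-1-(TESO)hex-5-ene, via primary TES ether 7 (not isolated)
Conditions: Et3SiCl (1.05 equiv), imidazole, CH2Cl2, −30 °C; then t-BuMe2SiOTf, 2,6-lutidine, −30 → 0 °C
Reagents that add atoms: chlorotriethylsilane, CC[Si](Cl)(CC)CC; tert-butyldimethylsilyl trifluoromethanesulfonate, CC(C)(C)[Si](C)(C)OS(=O)(=O)C(F)(F)F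
Why: One-pot differential silylation (the primary hydroxyl takes the silyl chloride, the hindered secondary one needs the silyl triflate) gives a primary ether that can later be oxidised directly and a robust non-chelating secondary ether, with no stereocentre touched.

**Eastern fragment**

Step 6
Reactants: 9 (2S)-but-3-ene-1,2-diol
Product: 10 (3S)-3,4-bis(TESO)but-1-ene
Conditions: Et3SiCl (2.4 equiv), imidazole, DMF, 0 °C → rt
Reagents that add atoms: chlorotriethylsilane, CC[Si](Cl)(CC)CC
Why: Standard silyl ether formation protects both hydroxyls; the stereocentre (later C4) comes unchanged from the chiral pool.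

Step 7
Reactants: 10 (3S)-3,4-bis(TESO)but-1-ene
Product: 11 (2R)-2,3-bis(TESO)propanal
Conditions: O3, CH2Cl2, −78 °C; then PPh3, −78 °C → rt
Reagents that add atoms: ozone, [O-][O+]=O
Why: Ozonolysis with reductive work-up cleaves the only alkene to the α-silyloxy aldehyde without touching the adjacent stereocentre.

Step 8
Reactants: 11 (2R)-2,3-bis(TESO)propanal
Product: 12 (2S,3Z)-4-iodo-1,2-bis(TESO)pent-3-ene
Conditions: [Ph3PEt]I, n-BuLi, THF, 0 °C; iodine, −78 °C; NaN(SiMe3)2, −78 → −20 °C; then 11, −78 → −20 °C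
Reagents that add atoms: ethyltriphenylphosphonium iodide, CC[P+](c1ccccc1)(c1ccccc1)c1ccccc1.[I-]; iodine, [I][I]
Why: Stork–Zhao-type Wittig olefination with the non-stabilised α-iodo ylide proceeds through the kinetically favoured cis-oxaphosphetane, placing iodine cis to the chain and giving the Z vinyl iodide that fixes the ring alkene geometry.

Step 9
Reactants: 12 (2S,3Z)-4-iodo-1,2-bis(TESO)pent-3-ene
Product: 13 (2S,3Z)-4-iodo-2-(TESO)pent-3-enal
Conditions: (COCl)2, DMSO, CH2Cl2, −78 °C; 12, −78 → −40 °C; i-Pr2NEt, −78 → −30 °C; used at once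
Reagents that add atoms: none
Why: Swern oxidation applied directly to the primary TES ether (chloride-assisted desilylation to the alkoxysulfonium salt, then ylide fragmentation) gives the aldehyde while the secondary TES ether stays, and the cold hindered-base quench protects the α-centre.

Step 10
Reactants: 13 (2S,3Z)-4-iodo-2-(TESO)pent-3-enal; 14 methyl prop-2-ynoate
Product: 15 methyl (4S,5Z)-3-hydroxy-6-iodo-2-methylidene-4-(TESO)hept-5-enoate (both C3 epimers)
Conditions: 14, i-Bu2AlH, N-methylmorpholine N-oxide, THF, 0 °C; then 13, 0 °C → rt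
Reagents that add atoms: none
Why: Hydroalumination of the propiolate gives the α-(methoxycarbonyl)vinylalane, which adds to the aldehyde to give the Morita–Baylis–Hillman-type adduct; the new carbinol centre is left uncontrolled because it becomes sp2 in step 12.

**Union and ring closure**

Step 11
Reactants: 8 (2R,3R)-2-(TBSO)-3-methyl-1-(TESO)hex-5-ene; 15 methyl (4S,5Z)-3-hydroxy-6-iodo-2-methylidene-4-(TESO)hept-5-enoate
Product: 17 methyl (4S,5Z,10R,11R)-11-(TBSO)-3-hydroxy-6,10-dimethyl-2-methylidene-4,12-bis(TESO)dodec-5-enoate (both C3 epimers), via B-alkyl-9-borabicyclononane 16 (not isolated)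
Conditions: 8, 9-BBN (1.3 equiv), THF, rt; then 15, Pd(dppf)Cl2 (5 mol %), AsPh3 (10 mol %), aqueous Cs2CO3, DMF, rt
Reagents that add atoms: none
Why: Hydroboration of the terminal alkene followed by B-alkyl Suzuki–Miyaura coupling (oxidative addition of the vinyl iodide to zerovalent palladium, transmetalation of the alkyl borate, reductive elimination) joins the fragments with retention of the Z alkene geometry.

Step 12
Reactants: 17 methyl (4S,5Z,10R,11R)-11-(TBSO)-3-hydroxy-6,10-dimethyl-2-methylidene-4,12-bis(TESO)dodec-5-enoate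
Product: 18 methyl (2Z,4S,5Z,10R,11R)-2-(bromomethyl)-11-(TBSO)-6,10-dimethyl-4,12-bis(TESO)dodeca-2,5-dienoate
Conditions: NBS, Me2S, CH2Cl2, −20 °C; then 17, −20 → 0 °C
Reagents that add atoms: N-bromosuccinimide, O=C1CCC(=O)N1Br
Why: Corey–Kim-type activation of the Baylis–Hillman alcohol as an alkoxysulfonium salt and SN2′ attack of bromide give the rearranged primary allylic bromide and erase the uncontrolled carbinol centre.

Step 13
Reactants: 18 methyl (2Z,4S,5Z,10R,11R)-2-(bromomethyl)-11-(TBSO)-6,10-dimethyl-4,12-bis(TESO)dodeca-2,5-dienoate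
Product: 19 methyl (2Z,4S,5Z,10R,11R)-2-(bromomethyl)-11-(TBSO)-6,10-dimethyl-12-oxo-4-(TESO)dodeca-2,5-dienoate
Conditions: (COCl)2, DMSO, CH2Cl2, −78 °C; 18, −78 → −40 °C; i-Pr2NEt, −78 → −30 °C; used at once
Reagents that add atoms: none
Why: Direct Swern oxidation of the primary TES ether as in step 9 gives the α-silyloxy aldehyde, while the secondary silyl ethers and the allylic bromide survive the cold, non-nucleophilic conditions.

Step 14
Reactants: 19 methyl (2Z,4S,5Z,10R,11R)-2-(bromomethyl)-11-(TBSO)-6,10-dimethyl-12-oxo-4-(TESO)dodeca-2,5-dienoate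
Product: 22 (3aR,4S,5Z,10R,11R,11aS)-11-(TBSO)-4-hydroxy-6,10-dimethyl-3-methylidene-3a,4,7,8,9,10,11,11a-octahydrocyclodeca[b]furan-2(3H)-one, via macrocyclic TMS ether ester 20 (not isolated), via TES-protected lactone 21 (not isolated)
Conditions: CrCl2 (20 mol %), (S,S)-3,6-di-tert-butyl-1,8-bis(4-isopropyl-4,5-dihydrooxazol-2-yl)-9H-carbazole (22 mol %), Mn powder (3 equiv), Me3SiCl (2 equiv), i-Pr2NEt (40 mol %), THF, rt, 19 added by syringe pump over 16 h (final 2 mM); filter; PPTS, CH2Cl2/MeOH 10:1, rt; then MeOH, 40 °C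
Reagents that add atoms: none
Why: Proposed new method: a chromium-catalysed, ligand-controlled intramolecular Nozaki–Hiyama–Kishi 2-(alkoxycarbonyl)allylation that closes the ten-membered carbocycle: CrCl2 (divalent chromium) reduces the allylic bromide in two one-electron steps to an η1-allyl complex of trivalent chromium held by the tridentate ligand, which adds through its γ-carbon (C3a) to the chromium-bound aldehyde in a closed chair transition state with the ring chain pseudo-equatorial on both reacting carbons (anti adduct, hence the trans ring fusion), on the Felkin–Anh face set by the C11 OTBS group and anti to the allylic OTES group of the A(1,3)-minimised allyl unit (the three preferences coincide and the ligand is chosen to reinforce that aldehyde face), after which Me3SiCl silylates the alkoxide to release trivalent chromium and zerovalent manganese returns it to the divalent state; mild acid then removes the TMS group first, so that the new C11a hydroxyl and not the still-protected C4 oxygen closes the γ-lactone before the TES group falls; the closest known reactions are the intermolecular catalytic asymmetric chromium 2-(alkoxycarbonyl)allylation of aldehydes and the stoichiometric CrCl2 Barbier macrocyclisation of 2-(bromomethyl)acrylate aldehydes to ten-membered sesquiterpene lactones.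

**Endgame**

Step 15
Reactants: 22 (3aR,4S,5Z,10R,11R,11aS)-11-(TBSO)-4-hydroxy-6,10-dimethyl-3-methylidene-3a,4,7,8,9,10,11,11a-octahydrocyclodeca[b]furan-2(3H)-one
Product: 23 (3aR,4R,5S,6R,10R,11R,11aS)-11-(TBSO)-5,6-epoxy-4-hydroxy-6,10-dimethyl-3-methylidenedecahydrocyclodeca[b]furan-2(3H)-one
Conditions: mCPBA, CH2Cl2, −20 → 0 °C
Reagents that add atoms: 3-chloroperoxybenzoic acid, OOC(=O)c1cccc(Cl)c1
Why: Hydroxyl-directed (Henbest) peracid epoxidation of the only electron-rich alkene: with a ring carbon cis to the carbinol, A(1,3) strain holds the carbinol hydrogen in the alkene plane and the hydrogen-bonded peracid delivers oxygen syn to the hydroxyl, which gives the threo (5S,6R) epoxide, while the conjugated methylidene does not react.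

Step 16
Reactants: 24 3-methylbut-2-enoic acid (two molecules)
Product: 25 3-methylbut-2-enoic anhydride
Conditions: 24 (2 equiv), DCC (1 equiv), CH2Cl2, 0 °C → rt; filter
Reagents that add atoms: 3-methylbut-2-enoic acid (the second molecule of 24), CC(C)=CC(=O)O
Why: Carbodiimide dehydration: the O-acylisourea formed from one molecule of the acid is acylated by the carboxyl group of a second molecule, giving the symmetrical anhydride and the urea; the anhydride is an acyl donor that avoids the ketene pathway and the β,γ-isomerisation seen with the acid chloride.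

Step 17
Reactants: 23 (3aR,4R,5S,6R,10R,11R,11aS)-11-(TBSO)-5,6-epoxy-4-hydroxy-6,10-dimethyl-3-methylidenedecahydrocyclodeca[b]furan-2(3H)-one; 25 3-methylbut-2-enoic anhydride
Product: 26 (3aR,4R,5S,6R,10R,11R,11aS)-11-(TBSO)-5,6-epoxy-6,10-dimethyl-3-methylidene-2-oxododecahydrocyclodeca[b]furan-4-yl 3-methylbut-2-enoate
Conditions: DMAP (0.3 equiv), pyridine, CH2Cl2, 0 °C → rt
Reagents that add atoms: none
Why: DMAP-catalysed acyl transfer esterifies the only free hydroxyl with retention at C4.

Step 18
Reactants: 26 (3aR,4R,5S,6R,10R,11R,11aS)-11-(TBSO)-5,6-epoxy-6,10-dimethyl-3-methylidene-2-oxododecahydrocyclodeca[b]furan-4-yl 3-methylbut-2-enoate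
Product: 27 (3aS,4R,5S,6R,10R,11R,11aS)-5,6-epoxy-11-hydroxy-6,10-dimethyl-3-methylidene-2-oxododecahydrocyclodeca[b]furan-4-yl 3-methylbut-2-enoate
Conditions: HF·pyridine, pyridine, THF, 0 °C → rt
Reagents that add atoms: none
Why: Fluoride-driven cleavage of the TBS ether under pyridine-buffered conditions frees the C11 hydroxyl without opening the oxirane or adding to the two enoates.

**Compound list**

1 | prop-2-yn-1-ol | C#CCO | starting material
2 | 3-bromoprop-1-ene (allyl bromide) | C=CCBr | starting material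
3 | hex-5-en-2-yn-1-ol | OCC#CCC=C | intermediate
4 | (2E)-hexa-2,5-dien-1-ol | OC/C=C/CC=C | intermediate
5 | [(2S,3S)-3-(prop-2-en-1-yl)oxiran-2-yl]methanol | OC[C@@H]1O[C@H]1CC=C | intermediate
6 | (2R,3R)-3-methylhex-5-ene-1,2-diol | OC[C@H](O)[C@H](C)CC=C | intermediate
7 | (2R,3R)-3-methyl-1-(TESO)hex-5-en-2-ol | CC[Si](CC)(CC)OC[C@H](O)[C@H](C)CC=C | intermediate
8 | (2R,3R)-2-(TBSO)-3-methyl-1-(TESO)hex-5-ene | CC[Si](CC)(CC)OC[C@H](O[Si](C)(C)C(C)(C)C)[C@H](C)CC=C | intermediate
9 | (2S)-but-3-ene-1,2-diol | C=C[C@H](O)CO | starting material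
10 | (3S)-3,4-bis(TESO)but-1-ene | C=C[C@H](O[Si](CC)(CC)CC)CO[Si](CC)(CC)CC | intermediate
11 | (2R)-2,3-bis(TESO)propanal | O=C[C@H](O[Si](CC)(CC)CC)CO[Si](CC)(CC)CC | intermediate
12 | (2S,3Z)-4-iodo-1,2-bis(TESO)pent-3-ene | C/C(I)=C/[C@H](O[Si](CC)(CC)CC)CO[Si](CC)(CC)CC | intermediate
13 | (2S,3Z)-4-iodo-2-(TESO)pent-3-enal | C/C(I)=C/[C@H](O[Si](CC)(CC)CC)C=O | intermediate
14 | methyl prop-2-ynoate | C#CC(=O)OC | starting material
15 | methyl (4S,5Z)-3-hydroxy-6-iodo-2-methylidene-4-(TESO)hept-5-enoate (both C3 epimers) | C/C(I)=C/[C@H](O[Si](CC)(CC)CC)C(O)C(=C)C(=O)OC | intermediate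
16 | 9-[(4R,5R)-5-(TBSO)-4-methyl-6-(TESO)hexyl]-9-borabicyclo[3.3.1]nonane | CC[Si](CC)(CC)OC[C@H](O[Si](C)(C)C(C)(C)C)[C@H](C)CCCB1C2CCCC1CCC2 | intermediate
17 | methyl (4S,5Z,10R,11R)-11-(TBSO)-3-hydroxy-6,10-dimethyl-2-methylidene-4,12-bis(TESO)dodec-5-enoate (both C3 epimers) | COC(=O)C(=C)C(O)[C@@H](O[Si](CC)(CC)CC)/C=C(/C)CCC[C@@H](C)[C@@H](O[Si](C)(C)C(C)(C)C)CO[Si](CC)(CC)CC | intermediate
18 | methyl (2Z,4S,5Z,10R,11R)-2-(bromomethyl)-11-(TBSO)-6,10-dimethyl-4,12-bis(TESO)dodeca-2,5-dienoate | COC(=O)/C(CBr)=C/[C@@H](O[Si](CC)(CC)CC)/C=C(/C)CCC[C@@H](C)[C@@H](O[Si](C)(C)C(C)(C)C)CO[Si](CC)(CC)CC | intermediate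
19 | methyl (2Z,4S,5Z,10R,11R)-2-(bromomethyl)-11-(TBSO)-6,10-dimethyl-12-oxo-4-(TESO)dodeca-2,5-dienoate | COC(=O)/C(CBr)=C/[C@@H](O[Si](CC)(CC)CC)/C=C(/C)CCC[C@@H](C)[C@@H](O[Si](C)(C)C(C)(C)C)C=O | intermediate
20 | methyl 2-[(1R,2S,3Z,8R,9R,10S)-9-(TBSO)-4,8-dimethyl-2-(TESO)-10-(TMSO)cyclodec-3-en-1-yl]prop-2-enoate | COC(=O)C(=C)[C@@H]1[C@@H](O[Si](CC)(CC)CC)/C=C(/C)CCC[C@@H](C)[C@@H](O[Si](C)(C)C(C)(C)C)[C@H]1O[Si](C)(C)C | intermediate
21 | (3aS,4S,5Z,10R,11R,11aS)-11-(TBSO)-6,10-dimethyl-3-methylidene-4-(TESO)-3a,4,7,8,9,10,11,11a-octahydrocyclodeca[b]furan-2(3H)-one | C=C1C(=O)O[C@@H]2[C@H](O[Si](C)(C)C(C)(C)C)[C@H](C)CCC/C(C)=C\[C@H](O[Si](CC)(CC)CC)[C@@H]12 | intermediate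
22 | (3aR,4S,5Z,10R,11R,11aS)-11-(TBSO)-4-hydroxy-6,10-dimethyl-3-methylidene-3a,4,7,8,9,10,11,11a-octahydrocyclodeca[b]furan-2(3H)-one | C=C1C(=O)O[C@@H]2[C@H](O[Si](C)(C)C(C)(C)C)[C@H](C)CCC/C(C)=C\[C@H](O)[C@@H]12 | intermediate
23 | (3aR,4R,5S,6R,10R,11R,11aS)-11-(TBSO)-5,6-epoxy-4-hydroxy-6,10-dimethyl-3-methylidenedecahydrocyclodeca[b]furan-2(3H)-one | C=C1C(=O)O[C@@H]2[C@H](O[Si](C)(C)C(C)(C)C)[C@H](C)CCC[C@@]3(C)O[C@H]3[C@H](O)[C@@H]12 | intermediate
24 | 3-methylbut-2-enoic acid | CC(C)=CC(=O)O | starting material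
25 | 3-methylbut-2-enoic anhydride | CC(C)=CC(=O)OC(=O)C=C(C)C | intermediate
26 | (3aR,4R,5S,6R,10R,11R,11aS)-11-(TBSO)-5,6-epoxy-6,10-dimethyl-3-methylidene-2-oxododecahydrocyclodeca[b]furan-4-yl 3-methylbut-2-enoate | C=C1C(=O)O[C@@H]2[C@H](O[Si](C)(C)C(C)(C)C)[C@H](C)CCC[C@@]3(C)O[C@H]3[C@H](OC(=O)C=C(C)C)[C@@H]12 | intermediate
27 | (3aS,4R,5S,6R,10R,11R,11aS)-5,6-epoxy-11-hydroxy-6,10-dimethyl-3-methylidene-2-oxododecahydrocyclodeca[b]furan-4-yl 3-methylbut-2-enoate (CNP0119422.2) | C=C1C(=O)O[C@@H]2[C@H](O)[C@H](C)CCC[C@@]3(C)O[C@H]3[C@H](OC(=O)C=C(C)C)[C@@H]12 | target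

**Step count**

Total steps: 18.
Longest linear sequence: 12 steps (steps 1–5, 11–15, 17, 18; the eastern branch, steps 6–10 then 11–15, 17, 18, is equally long).

**Three steps most likely to fail**

1. Step 14 (the new ring closure). The risks are slow catalyst turnover at high dilution, oligomerisation, loss of the δ-silyloxy group from the allylchromium species, and a macrocyclic transition state that departs from the acyclic anti/Felkin–Anh model. If the (S,S) ligand proves mismatched, its enantiomer is used. The fallback uses known chemistry, sets out from 19 and comes back to the route at 22. Compound 19 is added by syringe pump over 20 h to CrCl2 (8 equiv) in degassed THF/DMF at rt; this is the classical stoichiometric, ligand-free chromium Barbier macrocyclisation of a 2-(bromomethyl)enoate aldehyde, the established closure of ten-membered sesquiterpene lactone rings, here under substrate control only. Aqueous work-up and chromatography give the macrocyclic hydroxy ester methyl 2-[(1S,2S,3Z,8R,9R,10S)-9-(TBSO)-10-hydroxy-4,8-dimethyl-2-(TESO)cyclodec-3-en-1-yl]prop-2-enoate F1. PPTS in CH2Cl2/MeOH then closes the lactone and removes the TES group to give 22.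

2. Step 15 (face selectivity of the epoxidation). In the ten-membered ring the hydroxyl-directed peracid may not follow the acyclic threo rule and could deliver oxygen to the other face. The fallback sets out from 22 and comes back at 23 and puts the oxygen on the face opposite to the one an electrophile attacks. NBS in THF/H2O at 0 °C forms the bromonium ion, and water opens it anti at the tertiary carbon to give the bromohydrin (3aR,4R,5R,6R,10R,11R,11aS)-5-bromo-11-(TBSO)-4,6-dihydroxy-6,10-dimethyl-3-methylidenedecahydrocyclodeca[b]furan-2(3H)-one F2. DBU in CH2Cl2 at 0 °C closes it with inversion at C5 to 23.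

3. Step 8 (Z-selective iodo-olefination). The α,β-bis(silyloxy) aldehyde is labile, and the iodo ylide often gives moderate yield and incomplete Z selectivity. The fallback sets out from 11 and comes back at 12, building the geometry by cross-coupling instead. CBr4/PPh3 in CH2Cl2 at 0 °C (Corey–Fuchs dibromo-olefination) gives (2S)-4,4-dibromo-1,2-bis(TESO)but-3-ene F3. MeZnCl with Pd(DPEphos)Cl2 (2 mol %) in THF replaces selectively the bromine trans to the chain and gives (2S,3Z)-4-bromo-1,2-bis(TESO)pent-3-ene F4. t-BuLi in Et2O at −78 °C followed by iodine exchanges bromine for iodine with retention to give 12.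

Further compounds
F1 | step 14 | methyl 2-[(1S,2S,3Z,8R,9R,10S)-9-(TBSO)-10-hydroxy-4,8-dimethyl-2-(TESO)cyclodec-3-en-1-yl]prop-2-enoate | COC(=O)C(=C)[C@@H]1[C@@H](O[Si](CC)(CC)CC)/C=C(/C)CCC[C@@H](C)[C@@H](O[Si](C)(C)C(C)(C)C)[C@H]1O
F2 | step 15 | (3aR,4R,5R,6R,10R,11R,11aS)-5-bromo-11-(TBSO)-4,6-dihydroxy-6,10-dimethyl-3-methylidenedecahydrocyclodeca[b]furan-2(3H)-one | C=C1C(=O)O[C@@H]2[C@H](O[Si](C)(C)C(C)(C)C)[C@H](C)CCC[C@@](C)(O)[C@H](Br)[C@H](O)[C@@H]12
F3 | step 8 | (2S)-4,4-dibromo-1,2-bis(TESO)but-3-ene | BrC(Br)=C[C@H](O[Si](CC)(CC)CC)CO[Si](CC)(CC)CC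
F4 | step 8 | (2S,3Z)-4-bromo-1,2-bis(TESO)pent-3-ene | C/C(Br)=C/[C@H](O[Si](CC)(CC)CC)CO[Si](CC)(CC)CC
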